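Ring A is the phenol with OH para to its diaryl ether oxygen, ring B the phenol with OH ortho to its ether oxygen, ring C the 1,4-phenylene and ring D the 1,3-phenylene. The feature used is the CH2–CH2 bridge between rings C and D: its two carbons lie between two aryl carbons, hence the two aryl–CH2 bonds are disconnected and the C2 unit is supplied as a vinylene. A twofold Stille coupling of an acyclic diiodide with (E)-1,2-bis(tributylstannyl)ethene makes these two bonds and the 18-membered ring together, as an E-stilbene. The diiodide already contains both diaryl ethers, the ring A–ring B ethano bridge and two benzyl ethers.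

Key step: step 7

Remark: 1, 2 and 5 are taken as catalogue compounds, and the Wittig product 11 is carried on as an unseparated mixture of alkene isomers, so its SMILES bears no alkene descriptor.

Step 1
Reactants: 1 5-(benzyloxy)-2-hydroxybenzaldehyde; 2 3-iodophenylboronic acid
Product: 3 5-(benzyloxy)-2-(3-iodophenoxy)benzaldehyde
Conditions: Cu(OAc)2 (1.5 equiv), pyridine (5 equiv), 4 Å molecular sieves, CH2Cl2, air, rt; 2 in excess (2–3 equiv)
Reagents that add atoms: none
Why: Chan–Lam oxidative O-arylation, in which the phenoxide of 1 and the aryl group of 2 meet on copper and the C–O bond forms by reductive elimination at room temperature, where the C–I bond is inert, so the iodide is carried through without the statistical mixtures a diiodoarene partner would give.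

Step 2
Reactants: 4 4-(benzyloxy)-3-hydroxybenzaldehyde; 5 4-iodophenylboronic acid
Product: 6 4-(benzyloxy)-3-(4-iodophenoxy)benzaldehyde
Conditions: Cu(OAc)2 (1.5 equiv), pyridine (5 equiv), 4 Å molecular sieves, CH2Cl2, air, rt; 5 in excess (2 equiv)
Reagents that add atoms: none
Why: Chan–Lam O-arylation of an electron-rich ortho-alkoxy phenol, a substrate class for which this coupling is routine, with the aldehyde, the benzyl ether and the aryl iodide as spectators.

Step 3
Reactants: 6 4-(benzyloxy)-3-(4-iodophenoxy)benzaldehyde
Product: 7 [4-(benzyloxy)-3-(4-iodophenoxy)phenyl]methanol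
Conditions: NaBH4, MeOH/THF, 0 °C
Reagents that add atoms: none
Why: Hydride reduction of an aryl aldehyde (NaBH4 reduction), which touches neither the aryl iodide nor the benzyl and diaryl ethers.

Step 4
Reactants: 7 [4-(benzyloxy)-3-(4-iodophenoxy)phenyl]methanol
Product: 9 {[4-(benzyloxy)-3-(4-iodophenoxy)phenyl]methyl}triphenylphosphonium bromide, via benzylic bromide 8 (not isolated)
Conditions: PPh3·HBr, MeCN, reflux
Reagents that add atoms: triphenylphosphine hydrobromide, Br.c1ccc(cc1)P(c1ccccc1)c1ccccc1
Why: Phosphonium salt formation, in which HBr turns the para-alkoxy-activated benzylic alcohol into the bromide and PPh3 is quaternised by SN2 displacement, under weakly acidic conditions that leave the aryl benzyl ether and the aryl iodide intact.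

Step 5
Reactants: 9 {[4-(benzyloxy)-3-(4-iodophenoxy)phenyl]methyl}triphenylphosphonium bromide; 3 5-(benzyloxy)-2-(3-iodophenoxy)benzaldehyde
Product: 11 4-(benzyloxy)-2-{2-[4-(benzyloxy)-3-(4-iodophenoxy)phenyl]ethenyl}-1-(3-iodophenoxy)benzene (E/Z mixture), via phosphorus ylide 10 (not isolated)
Conditions: K2CO3, 18-crown-6 (cat.), CH2Cl2, reflux
Reagents that add atoms: none
Why: Wittig olefination of an aryl aldehyde by a semi-stabilised benzylic ylide generated with a mild carbonate base, the alkene geometry being of no consequence because the double bond is saturated in step 6.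

Step 6
Reactants: 11 stilbene diiodide (E/Z mixture)
Product: 12 4-(benzyloxy)-2-{2-[4-(benzyloxy)-3-(4-iodophenoxy)phenyl]ethyl}-1-(3-iodophenoxy)benzene
Conditions: TsNHNH2 (excess, in portions), NaOAc, THF/H2O, reflux
Reagents that add atoms: none
Why: Diimide reduction, a concerted syn transfer of two hydrogens from HN=NH generated in the flask, saturates the non-polar C=C bond and cannot cleave C–I or benzylic C–O bonds, which hydrogenation over palladium would attack.

Step 7
Reactants: 12 open-chain diiodide; 13 (E)-1,2-bis(tributylstannyl)ethene
Product: 16 macrocyclic E-stilbene dibenzyl ether, via ring-D vinylstannane 14 (not isolated), via ring-C vinylstannane 15 (not isolated)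
Conditions: Pd2(dba)3 (10 mol %), AsPh3 (40 mol %), DMF/THF, 60 °C, ca. 2 mM in 12, 13 (1.05 equiv) by syringe pump; aqueous KF work-up
Reagents that add atoms: none
Why: Zerovalent palladium, released from Pd2(dba)3 and kept reactive by the weakly bound AsPh3, inserts into one C–I bond of 12, one tin end of 13 transmetalates and reductive elimination gives an aryl (E)-2-stannylvinyl intermediate (14 or 15, whichever iodide reacts first; both converge), after which oxidative addition at the remaining C–I bond, transmetalation within the same molecule and reductive elimination close the ring. The closest known reaction type is the Stille cross-coupling used twice in one flask to stitch a dihalide together with a 1,2-distannylethene. The 18-membered ring is closed by an intramolecular aryl–alkenyl coupling between two sp2 carbons, the new alkene lying inside the ring. No stereocentre is formed, and the E geometry comes from 13 because transmetalation and reductive elimination both retain alkene configuration. The step needs ring closure to win over chain growth and over capping of both iodides by two molecules of 13, which high dilution of 12 and slow addition of 13 should secure. Chemoselectivity rests on the substrate, since the two C–I bonds are its only sites that react with zerovalent palladium while the benzyl ethers, the diaryl ethers and the saturated bridge are inert.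

Step 8
Reactants: 16 macrocyclic E-stilbene dibenzyl ether
Product: 18 dihydroptychantol A, via saturated macrocyclic dibenzyl ether 17 (not isolated)
Conditions: H2 (1 atm), 10% Pd/C, EtOAc/MeOH, rt
Reagents that add atoms: none
Why: Heterogeneous catalytic hydrogenation and hydrogenolysis over palladium, in which H2 adds to the stilbene and both benzylic C–O bonds are cleaved, whereas the diaryl ether C–O bonds resist these mild conditions.

Compound list
1 | 5-(benzyloxy)-2-hydroxybenzaldehyde | O=Cc1cc(OCc2ccccc2)ccc1O | starting material
2 | 3-iodophenylboronic acid | OB(O)c1cccc(I)c1 | starting material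
3 | 5-(benzyloxy)-2-(3-iodophenoxy)benzaldehyde | O=Cc1cc(OCc2ccccc2)ccc1Oc1cccc(I)c1 | intermediate
4 | 4-(benzyloxy)-3-hydroxybenzaldehyde | O=Cc1ccc(OCc2ccccc2)c(O)c1 | starting material
5 | 4-iodophenylboronic acid | OB(O)c1ccc(I)cc1 | starting material
6 | 4-(benzyloxy)-3-(4-iodophenoxy)benzaldehyde | O=Cc1ccc(OCc2ccccc2)c(Oc2ccc(I)cc2)c1 | intermediate
7 | [4-(benzyloxy)-3-(4-iodophenoxy)phenyl]methanol | OCc1ccc(OCc2ccccc2)c(Oc2ccc(I)cc2)c1 | intermediate
8 | 1-(benzyloxy)-4-(bromomethyl)-2-(4-iodophenoxy)benzene (formed in the flask, not isolated) | BrCc1ccc(OCc2ccccc2)c(Oc2ccc(I)cc2)c1 | intermediate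
9 | {[4-(benzyloxy)-3-(4-iodophenoxy)phenyl]methyl}triphenylphosphonium bromide | [Br-].Ic1ccc(cc1)Oc1cc(C[P+](c2ccccc2)(c2ccccc2)c2ccccc2)ccc1OCc1ccccc1 | intermediate
10 | phosphorus ylide of 9 (formed in the flask, not isolated) | Ic1ccc(cc1)Oc1cc(C=P(c2ccccc2)(c2ccccc2)c2ccccc2)ccc1OCc1ccccc1 | intermediate
11 | 4-(benzyloxy)-2-{2-[4-(benzyloxy)-3-(4-iodophenoxy)phenyl]ethenyl}-1-(3-iodophenoxy)benzene, E/Z mixture | Ic1cccc(c1)Oc1ccc(OCc2ccccc2)cc1C=Cc1ccc(OCc2ccccc2)c(c1)Oc1ccc(I)cc1 | intermediate
12 | 4-(benzyloxy)-2-{2-[4-(benzyloxy)-3-(4-iodophenoxy)phenyl]ethyl}-1-(3-iodophenoxy)benzene (open-chain diiodide) | Ic1cccc(c1)Oc1ccc(OCc2ccccc2)cc1CCc1ccc(OCc2ccccc2)c(c1)Oc1ccc(I)cc1 | intermediate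
13 | (E)-1,2-bis(tributylstannyl)ethene | CCCC[Sn](CCCC)(CCCC)/C=C/[Sn](CCCC)(CCCC)CCCC | starting material
14 | 12 with the ring D iodide replaced by (E)-2-(tributylstannyl)vinyl (formed in the flask, not isolated) | CCCC[Sn](CCCC)(CCCC)/C=C/c1cccc(c1)Oc1ccc(OCc2ccccc2)cc1CCc1ccc(OCc2ccccc2)c(c1)Oc1ccc(I)cc1 | intermediate
15 | 12 with the ring C iodide replaced by (E)-2-(tributylstannyl)vinyl (formed in the flask, not isolated) | Ic1cccc(c1)Oc1ccc(OCc2ccccc2)cc1CCc1ccc(OCc2ccccc2)c(c1)Oc1ccc(cc1)/C=C/[Sn](CCCC)(CCCC)CCCC | intermediate
16 | macrocyclic E-stilbene dibenzyl ether (18-membered ring; rings C and D joined by (E)-CH=CH, rings A and B by CH2CH2, benzyl ethers on rings A and B) | c1ccccc1COc1ccc2c(c1)CCc1ccc(OCc3ccccc3)c(c1)Oc1ccc(cc1)/C=C/c1cccc(c1)O2 | intermediate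
17 | saturated macrocyclic dibenzyl ether, di-O-benzyl dihydroptychantol A (formed in the flask, not isolated) | c1ccccc1COc1ccc2c(c1)CCc1ccc(OCc3ccccc3)c(c1)Oc1ccc(cc1)CCc1cccc(c1)O2 | intermediate
18 | dihydroptychantol A | Oc1ccc2c(c1)CCc1ccc(O)c(c1)Oc1ccc(cc1)CCc1cccc(c1)O2 | target

Total step count: 8
Longest linear sequence: 7 steps (steps 2 to 8)

Steps most likely to fail

Step 7. Chain growth by a second coupling between two molecules, capping of both iodides by two stannane molecules, or loss of tin from the vinylstannane by protonation could outrun ring closure. The fallback sets out from 12 and closes the same ring by carbonyl coupling. A twofold iodine–magnesium exchange with i-PrMgCl·LiCl in THF at −20 to 0 °C and a DMF quench should give the dialdehyde F1. An intramolecular McMurry coupling of F1 (TiCl4, Zn, pyridine, THF, reflux, slow addition at high dilution) should then give the macrocyclic stilbene as 16 together with its Z isomer F2. The fallback comes back at 16, and F2 is carried through step 8 alongside it to 18.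

Step 1. The ortho-formyl phenoxide can bind divalent copper as a chelate and slow C–O bond formation, while the boronic acid is used up by protodeboronation and oxidation. The fallback sets out from 1 and is an Ullmann condensation with an excess of 1,3-diiodobenzene (CuI, N,N-dimethylglycine, Cs2CO3, dioxane, 90 °C). It forms the same C–O bond from an aryl iodide electrophile under catalysis by monovalent copper. The excess of the symmetric diiodide should hold back double substitution. The fallback comes back at 3 and makes no compound outside the list (F0).

Step 8. Tin or arsenic residues from step 7 could poison the catalyst, so that hydrogenolysis stalls at partly benzylated material. The fallback sets out from 16 and separates the two tasks without a heterogeneous catalyst. Diimide (TsNHNH2, NaOAc, THF/H2O, reflux) should saturate the alkene to give 17 as an isolated compound. BCl3 with pentamethylbenzene in CH2Cl2 at −78 °C should then cleave both benzyl ethers. The fallback comes back at 18 and makes no compound outside the list (F0).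

Further compounds
F1 | step 7 | 3-[4-(benzyloxy)-2-{2-[4-(benzyloxy)-3-(4-formylphenoxy)phenyl]ethyl}phenoxy]benzaldehyde | O=Cc1cccc(c1)Oc1ccc(OCc2ccccc2)cc1CCc1ccc(OCc2ccccc2)c(c1)Oc1ccc(C=O)cc1
F2 | step 7 | Z isomer of the macrocyclic stilbene dibenzyl ether 16 | c1ccccc1COc1ccc2c(c1)CCc1ccc(OCc3ccccc3)c(c1)Oc1ccc(cc1)/C=C\c1cccc(c1)O2
F0 | step 1 | none | none
F0 | step 8 | none | none
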